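Two questions stood on this flask, and I could reckon on the first.

common to all: first end groups 0.78 M
- Tuesday's: second end groups 0.50 equiv (fed, over 20 h); scavenger 1.2 equiv; run made earlier; the fed solution adds 0.10 times the starting volume
- Monday's: second end groups 0.75 equiv (fed, over 20 h); scavenger 1.2 equiv; run made earlier; the fed solution adds 0.10 times the starting volume
- Saturday's: second end groups 1 equiv (fed, over 20 h); scavenger 0.60 equiv; run made earlier; the fed solution adds 0.10 times the starting volume
- flask: second end groups 1.00 equiv (fed, over 20 h); scavenger 1.20 equiv; the fed solution adds 0.10 times the starting volume; time 40 h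

| run | time / h | first end groups / % | links / % |
|---|---|---|---|
| Tuesday's | 2.00 | 62 | 2 |
| Tuesday's | 3.00 | 49 | 2 |
| Tuesday's | 4.00 | 44 | 0 |
| Tuesday's | 6.00 | 31 | 6 |
| Tuesday's | 10.0 | 18 | 3 |
| Tuesday's | 15.0 | 16 | 10 |
| Tuesday's | 25.0 | 4 | 16 |
| Monday's | 3.00 | 53 | 6 |
| Monday's | 6.00 | 37 | 3 |
| Monday's | 10.0 | 20 | 13 |
| Monday's | 15.0 | 11 | 15 |
| Monday's | 20.0 | 2 | 24 |
| Monday's | 25.0 | 4 | 24 |
| Saturday's | 5.00 | 34 | 7 |
| Saturday's | 10.0 | 18 | 16 |
| Saturday's | 15.0 | 12 | 19 |
| Saturday's | 20.0 | 2 | 25 |
| Saturday's | 25.0 | 0 | 26 |

(scatter of a reading: 2 percentage points)

* part of the first end groups that has reacted at 40 h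
* share of the unused second end groups that is free and not bound as idle adduct, at 40 h

- charges are per starting volume, the dose included; the dosed solution carries all of it
- the earlier runs do not show how much of second end groups is bound; that part of a forecast is a guess

At 10.0 h the first end groups stood at 18 %, 20 % and 18 % in Tuesday's, Monday's and Saturday's runs, though second end groups and scavenger differed. Tuesday's run had 49 % left at 3.00 h, and the next 3.00 h took it down to 31 %, so the fall slowed, and I read it as first end groups consuming one another. I took τ from Tuesday's reading at 4.00 h, as time divided by (reciprocal of the fraction left minus one): τ = 3.14 h, the self-loss time, meaning the second-order half-life at the charged concentration.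

Two versions of the flask solve in the head. If first end groups met only each other, 7.28 % would stay at 40 h. If the 1.00 equiv dosed took them one to one, the end state would hold none. Links are a second way out, so I put the real flask between these. Saturday's run, with this flask's second end groups but half its scavenger, read 2 % at 20.0 h, below the 13.6 % of the self-loss version, so I committed to 98.0 % reacted or more for this flask. For the free share the readings showed nothing, and I set no number.

The forecast, calling that share “still largely a guess”, gave 99 % and 50 %; the flask gave 99.9 % and >99.9 %.

    first end groups + second end groups ⇌ links + released group (K = 7.40, k = 9.27 × 10⁻⁵ L mol⁻¹ s⁻¹)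
    second end groups + released group ⇌ idle adduct, settled at all times (K = 4.10 L mol⁻¹)
    scavenger + released group → scavenged by-product (k = 0.00109 L mol⁻¹ s⁻¹)
    2 first end groups → self-condensation product (k = 5.58 × 10⁻⁵ L mol⁻¹ s⁻¹)

The flask held 0.115 % of its first end groups at 40.0 h, inside my bounds. Read as second order, τ for a neighbour flask, the same recipe started at 0.20 M of first end groups, becomes 12.3 h, so its self-loss version leaves 23.5 %; that neighbour held 9.0 % at 40.0 h. The flask had not quite stopped: by 400 h its first end groups lose their last 0.11 percentage points and its idle adduct goes from 1.40 × 10⁻⁴ M to 0 M, while links stand at 28.7 % after 28.6 % and second end groups at 71.3 % after 71.4 %.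

The numbers in the tables were computed from invented constants; scatter was added.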